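**Plan**
1. Ring numbering: C1 (quaternary oxirane carbon, bears C7H2OBz), C2 (CHOH), C3 (CHOBz), C4=C5, C6 (oxirane CH). The enabling feature is the cyclohexene whose C4=C5 bond lies between two oxygen-bearing carbons, C3 and C6; this is a furan [4+2] retron in which the oxirane oxygen on C6 is the furan oxygen.
2. Retrosynthesis: remove the C7–O benzoate and return C7 to an aldehyde; open the oxirane to a C6–OH/C1–Br bromohydrin and rejoin the C6 oxygen to C3 as a 1,4-oxygen bridge (benzoyl moved from O3 back to O2); then cut C2–C3 and C1–C6 together, giving furan and the enol benzoate of bromomalonaldehyde.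
3. Forward order of rings: the cycloaddition makes the carbocycle and leaves the furan oxygen as a bridge (7-oxabicyclo[2.2.1]heptene); the bridge is opened at C3 and the same oxygen closes the oxirane on C1 (7-oxabicyclo[4.1.0]heptene); reduction and benzoylation at C7 finish.
4. Stereochemistry: absolute configuration from the chiral oxazaborolidinone in the cycloaddition; C1/C2 from the Z enal and the exo-formyl transition state; C3 by inversion through a benzoxonium ion; C6 keeps the bridge configuration, so the oxirane ends on the face opposite O2 and O3.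

Key step: step 2

Assumption: the catalyst from (R)-tryptophan is taken to send furan to the Si face of the bromine-bearing carbon of 3, as the face-shielding model for 2-bromoacrolein implies; should the sense be the reverse, the catalyst from (S)-tryptophan is used instead.

**Step 1**
Reactants: 1 bromomalonaldehyde (2-bromopropanedial, reacting as its enol); 2 benzoyl chloride
Product: 3 (Z)-2-bromo-3-oxoprop-1-en-1-yl benzoate (benzoyloxy cis to bromine, trans to formyl)
Conditions: Et3N (1.1 equiv), CH2Cl2, −20 to 0 °C
Reagents that add atoms: none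
Why: O-acylation of a vinylogous acid by an acid chloride; the extended enolate should place the new benzoyloxy group trans to the remaining formyl group, which is the Z isomer.

**Step 2**
Reactants: 3 (Z)-2-bromo-3-oxoprop-1-en-1-yl benzoate; 4 furan
Product: 5 (1R,2S,3R,4S)-3-bromo-3-formyl-7-oxabicyclo[2.2.1]hept-5-en-2-yl benzoate (bromine and benzoyloxy endo, formyl exo)
Conditions: 4 (10 equiv), (4R)-2-butyl-4-(1H-indol-3-ylmethyl)-3-(4-methylphenylsulfonyl)-1,3,2-oxazaborolidin-5-one (10 mol %), CH2Cl2, −78 to −40 °C
Reagents that add atoms: none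
Why: Concerted but asynchronous [4π+2π] cycloaddition (Diels–Alder reaction) of furan to the enal, whose formyl oxygen is bound to the boron of the catalyst; the closest known reaction type is the oxazaborolidinone-catalysed addition of 2-bromoacrolein to furan. It closes one ring, the cyclohexene, by suprafacial bond formation on both partners (C2–C3 and C1–C6), and so turns the furan ring into the 1,4-oxygen bridge. C1 and C2 take their relative configuration from the Z geometry of 3 (bromine cis to benzoyloxy), the bridgeheads C3 and C6 from cis addition across furan, and the relation between the two pairs from the exo-formyl, endo-bromine transition state that α-halo enals favour. The absolute configuration is set by the catalyst, whose indole unit covers one face of the bound enal so that furan adds to the Si face of the bromine-bearing carbon. The step needs cycloaddition to win over conjugate substitution of the enol benzoate by furan, exo-formyl over endo-formyl closure, and one enal face over the other; the α-bromine, the s-cis boron-bound enal and the low temperature are meant to secure these. The adduct then carries bromine anti to the bridge on C1 and benzoate anti to the bridge on C2, the two relations that step 3 uses.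

**Step 3**
Reactants: 5 (1R,2S,3R,4S)-3-bromo-3-formyl-7-oxabicyclo[2.2.1]hept-5-en-2-yl benzoate
Product: 8 (1R,2S,3S,6S)-1-formyl-2-hydroxy-7-oxabicyclo[4.1.0]hept-4-en-3-yl benzoate, via benzoxonium trifluoroborate zwitterion 6 (not isolated), via bromohydrin 7 (not isolated)
Conditions: BF3·OEt2 (1.5 equiv), CH2Cl2, −40 to 0 °C; H2O, then aq NaHCO3; crude product, Ag2O (1.5 equiv), CH2Cl2, rt, dark
Reagents that add atoms: water, O
Why: BF3 on the bridge oxygen makes it a leaving group at the allylic bridgehead C3, and the endo benzoate on C2 attacks C3 from the rear (anchimeric assistance as in the acid-mediated opening of 7-oxanorbornanes and in Woodward–Prévost acyloxonium chemistry) to give the cis-fused benzoxonium ion with inversion at C3; water should open this to the cis hydroxy benzoate with expulsion of the better leaving O2 (β to bromine and formyl), leaving benzoyl on O3, and the freed C6 alkoxide, anti to bromine, closes the oxirane by intramolecular SN2 with inversion at C1 (the ring-closing half of a Darzens reaction).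

**Step 4**
Reactants: 8 (1R,2S,3S,6S)-1-formyl-2-hydroxy-7-oxabicyclo[4.1.0]hept-4-en-3-yl benzoate
Product: 9 (1R,2S,3S,6S)-2-hydroxy-1-(hydroxymethyl)-7-oxabicyclo[4.1.0]hept-4-en-3-yl benzoate
Conditions: NaBH4 (0.5 equiv), CeCl3·7H2O (1 equiv), MeOH/CH2Cl2, −40 °C
Reagents that add atoms: none
Why: Luche reduction takes the aldehyde to the primary alcohol under near-neutral conditions that should leave benzoate, oxirane and alkene untouched; no stereocenter is formed.

**Step 5**
Reactants: 9 (1R,2S,3S,6S)-2-hydroxy-1-(hydroxymethyl)-7-oxabicyclo[4.1.0]hept-4-en-3-yl benzoate; 2 benzoyl chloride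
Product: 10 [(1R,2S,3S,6S)-3-(benzoyloxy)-2-hydroxy-7-oxabicyclo[4.1.0]hept-4-en-1-yl]methyl benzoate (target)
Conditions: 2 (1.1 equiv), 2,4,6-collidine, CH2Cl2, −40 to 0 °C
Reagents that add atoms: none
Why: Acylation with an acid chloride and a hindered pyridine base at low temperature should be much faster at the primary hydroxyl than at the secondary C2 hydroxyl, which is flanked by the quaternary oxirane carbon and the C3 benzoate; no stereocenter is touched.

**Compound list**
1 | bromomalonaldehyde (2-bromopropanedial) | O=CC(Br)C=O | starting material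
2 | benzoyl chloride | O=C(Cl)c1ccccc1 | starting material
3 | (Z)-2-bromo-3-oxoprop-1-en-1-yl benzoate | O=C/C(Br)=C/OC(=O)c1ccccc1 | intermediate
4 | furan | c1ccoc1 | starting material
5 | (1R,2S,3R,4S)-3-bromo-3-formyl-7-oxabicyclo[2.2.1]hept-5-en-2-yl benzoate | O=C[C@]1(Br)[C@@H](OC(=O)c3ccccc3)[C@H]2C=C[C@@H]1O2 | intermediate
6 | benzoxonium trifluoroborate zwitterion (2-phenyl-1,3-dioxolan-2-ylium cis-fused across C2–C3 on the face opposite the former bridge; C6–O–BF3 anion; bromine and formyl on C1 unchanged) | O=C[C@]1(Br)[C@H]2OC(c3ccccc3)=[O+][C@H]2C=C[C@@H]1O[B-](F)(F)F | intermediate (not isolated)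
7 | (1S,4S,5R,6S)-5-bromo-5-formyl-4,6-dihydroxycyclohex-2-en-1-yl benzoate | O=C[C@]1(Br)[C@@H](O)[C@@H](OC(=O)c2ccccc2)C=C[C@@H]1O | intermediate (not isolated)
8 | (1R,2S,3S,6S)-1-formyl-2-hydroxy-7-oxabicyclo[4.1.0]hept-4-en-3-yl benzoate | O=C[C@]12O[C@H]1C=C[C@H](OC(=O)c1ccccc1)[C@@H]2O | intermediate
9 | (1R,2S,3S,6S)-2-hydroxy-1-(hydroxymethyl)-7-oxabicyclo[4.1.0]hept-4-en-3-yl benzoate | OC[C@]12O[C@H]1C=C[C@H](OC(=O)c1ccccc1)[C@@H]2O | intermediate
10 | [(1R,2S,3S,6S)-3-(benzoyloxy)-2-hydroxy-7-oxabicyclo[4.1.0]hept-4-en-1-yl]methyl benzoate | O=C(OC[C@]12O[C@H]1C=C[C@H](OC(=O)c1ccccc1)[C@@H]2O)c1ccccc1 | target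

Total step count: 5
Longest linear sequence: 5 steps (1 → 3 → 5 → 8 → 9 → 10)

**Steps most likely to fail**

Step 2. Furan may add to the β-carbon of the boron-bound enal and lose benzoate (vinylogous acyl substitution) before the second bond closes, or the cycloaddition may be too slow at temperatures where the adduct does not revert. Fallback, from 3 and 4 back to 5: cycloaddition without any Lewis acid at about 12 kbar (CH2Cl2, room temperature), where the concerted path is favoured by its negative activation volume, would give 5 together with its mirror image (1S,2R,3S,4R)-3-bromo-3-formyl-7-oxabicyclo[2.2.1]hept-5-en-2-yl benzoate F1. Condensation of the mixture with (1R,2R)-N,N′-dimethyl-1,2-diphenylethane-1,2-diamine (molecular sieves, Et2O) would give the aminal of 5 F2 and the aminal of the mirror image F3, diastereomers to be separated by chromatography. Hydrolysis of F2 (dilute aqueous HCl/Et2O, 0 °C) returns 5, where the route is rejoined.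

Step 3. The Lewis acid may ionise the allylic bridgehead past the benzoxonium stage (allyl cation, loss of water, aromatisation), the orthoacid may collapse or later shift with benzoyl on O2, and the α-bromo-β-hydroxy aldehyde may fragment by retro-aldol cleavage instead of closing. Fallback, from 5 to 10: the aldehyde is taken out before the bridge is opened. Luche reduction should give the bromo alcohol (1R,2S,3R,4S)-3-bromo-3-(hydroxymethyl)-7-oxabicyclo[2.2.1]hept-5-en-2-yl benzoate F4, and benzoylation (2, pyridine) the dibenzoate F5. BF3·OEt2 then leads through the benzoxonium zwitterion F6 and, after water, the bromohydrin F7, in which no retro-aldol path exists; Ag2O closes the oxirane to give 10 directly, so that steps 4 and 5 fall away.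

Step 5. Acylation may fail to tell the primary from the secondary hydroxyl, and the base may set off benzoyl migration from O3 to O2 or Payne rearrangement of the 2,3-epoxy alcohol. Fallback, from 9 to 10: base-free, enzyme-controlled acyl transfer (vinyl benzoate, immobilised Candida antarctica lipase B, tert-butyl methyl ether, 30 °C), which acylates primary hydroxyls only; it makes no new compound (F0).

**Further compounds**
F1 | step 2 | (1S,2R,3S,4R)-3-bromo-3-formyl-7-oxabicyclo[2.2.1]hept-5-en-2-yl benzoate (mirror image of 5) | O=C[C@@]1(Br)[C@H](OC(=O)c3ccccc3)[C@@H]2C=C[C@H]1O2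
F2 | step 2 | (1R,2S,3R,4S)-3-bromo-3-[(4R,5R)-1,3-dimethyl-4,5-diphenylimidazolidin-2-yl]-7-oxabicyclo[2.2.1]hept-5-en-2-yl benzoate (aminal of 5) | CN1[C@H](c2ccccc2)[C@@H](c2ccccc2)N(C)C1[C@]3(Br)[C@@H](OC(=O)c4ccccc4)[C@H]5C=C[C@@H]3O5
F3 | step 2 | (1S,2R,3S,4R)-3-bromo-3-[(4R,5R)-1,3-dimethyl-4,5-diphenylimidazolidin-2-yl]-7-oxabicyclo[2.2.1]hept-5-en-2-yl benzoate (aminal of F1) | CN1[C@H](c2ccccc2)[C@@H](c2ccccc2)N(C)C1[C@@]3(Br)[C@H](OC(=O)c4ccccc4)[C@@H]5C=C[C@H]3O5
F4 | step 3 | (1R,2S,3R,4S)-3-bromo-3-(hydroxymethyl)-7-oxabicyclo[2.2.1]hept-5-en-2-yl benzoate | OC[C@]1(Br)[C@@H](OC(=O)c3ccccc3)[C@H]2C=C[C@@H]1O2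
F5 | step 3 | (1R,2S,3R,4S)-3-[(benzoyloxy)methyl]-3-bromo-7-oxabicyclo[2.2.1]hept-5-en-2-yl benzoate | O=C(OC[C@]1(Br)[C@@H](OC(=O)c3ccccc3)[C@H]2C=C[C@@H]1O2)c1ccccc1
F6 | step 3 | benzoxonium trifluoroborate zwitterion of F5 (2-phenyl-1,3-dioxolan-2-ylium cis-fused across C2–C3; C6–O–BF3 anion; C1 bears bromine and CH2OBz) | O=C(OC[C@]1(Br)[C@H]2OC(c3ccccc3)=[O+][C@H]2C=C[C@@H]1O[B-](F)(F)F)c1ccccc1
F7 | step 3 | (1S,4S,5R,6S)-5-[(benzoyloxy)methyl]-5-bromo-4,6-dihydroxycyclohex-2-en-1-yl benzoate | O=C(OC[C@]1(Br)[C@@H](O)[C@@H](OC(=O)c2ccccc2)C=C[C@@H]1O)c1ccccc1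
F0 | step 5 | none | none
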